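## Retrosynthetic overview

1. Numbering (drimane): ring A = C1–C5 + C10 (gem-dimethyl on C4, angular methyl on C10); ring B = C5–C10 (C7=C8, methyl on C8); the chain leaves C9 as C11–C12–C13=C14 and onward.
2. C12–C13 (sp3–sp2): hydroboration/Suzuki–Miyaura coupling of a 9-vinyl-drim-7-ene with a C14 (E,E)-alkenyl iodide made from geranyl bromide.
3. Ring B is formed last, at C6–C7: 6-endo-trig cyclization of a C7 vinyl radical (from a monocyclic alkenyl iodide) onto the exocyclic C5=C6 methylene of ring A, then H-transfer to C5 (trans fusion).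
4. C9–C10: an enantioselective Ireland–Claisen rearrangement of β-cyclogeranyl but-3-enoate sets quaternary C10 and tertiary C9 together and unveils C5=C6; ring A is bought as β-cyclocitral.
5. Enabling feature: the exocyclic C5=C6 alkene of ring A lies between two quaternary carbons (C4 and C10). C5 has no allylic hydrogen and is closed to attack, so the C7 radical must bond to the CH2 terminus C6, and the axial methyl groups on C4 and C10 screen one face of the resulting C5 radical.

Key step: step 8

Assumption: the (R,R)-configured diazaborolidine bromide is taken to deliver the (2R,1'R) acid 6, by analogy with (E)-allylic esters that carry a methyl group cis to the CH2–O arm; should the first run give the antipode, the (S,S)-reagent is used and nothing else changes.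

## Route

Step 1
Reactants: 1 β-cyclocitral
Product: 2 β-cyclogeraniol
Conditions: NaBH4, MeOH, 0 °C
Reagents that add atoms: none
Why: 1,2-reduction of the hindered enal by borohydride gives the primary allylic alcohol without touching the tetrasubstituted alkene.

Step 2
Reactants: 2 β-cyclogeraniol; 3 but-3-enoic acid
Product: 4 (2,6,6-trimethylcyclohex-1-en-1-yl)methyl but-3-enoate
Conditions: DCC, DMAP (5 mol%), CH2Cl2, 0 °C
Reagents that add atoms: none
Why: Steglich esterification of a primary allylic alcohol at 0 °C, where the β,γ-double bond of the acid should not move into conjugation.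

Step 3
Reactants: 4 (2,6,6-trimethylcyclohex-1-en-1-yl)methyl but-3-enoate
Product: 6 (2R)-2-[(1R)-1,3,3-trimethyl-2-methylidenecyclohexyl]but-3-enoic acid, via boron ketene acetal 5 (not isolated)
Conditions: (4R,5R)-2-bromo-1,3-bis{[3,5-bis(trifluoromethyl)phenyl]sulfonyl}-4,5-diphenyl-1,3,2-diazaborolidine (1.2 equiv), i-Pr2NEt (1.4 equiv), CH2Cl2, −78 °C; then −20 → 4 °C; aq. work-up
Reagents that add atoms: none
Why: Enantioselective Ireland–Claisen rearrangement through a chiral boron dienolate with the vinyl group cis to O–B, whose chair transition state places the C10 methyl (cis to the CH2–O arm on the ring alkene) axial and the vinyl group equatorial, so that C9–H ends up anti to C10–Me, while the C2-symmetric sulfonamide ligand on boron selects the alkene face and thereby the absolute configuration of quaternary C10 and of C9.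

Step 4
Reactants: 6 (2R)-2-[(1R)-1,3,3-trimethyl-2-methylidenecyclohexyl]but-3-enoic acid
Product: 7 (2R)-2-[(1R)-1,3,3-trimethyl-2-methylidenecyclohexyl]but-3-en-1-ol
Conditions: LiAlH4, Et2O, 0 °C → rt
Reagents that add atoms: none
Why: Hydride reduction of the carboxylic acid to the primary alcohol leaves the isolated alkenes and both stereocentres untouched.

Step 5
Reactants: 7 (2R)-2-[(1R)-1,3,3-trimethyl-2-methylidenecyclohexyl]but-3-en-1-ol
Product: 8 (2R)-2-[(1R)-1,3,3-trimethyl-2-methylidenecyclohexyl]but-3-enal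
Conditions: Dess–Martin periodinane, NaHCO3, CH2Cl2, 0 °C; used crude at once
Reagents that add atoms: none
Why: Dess–Martin oxidation under buffered, non-basic conditions stops at the β,γ-unsaturated aldehyde, whose C9–H is shielded by the neighbouring quaternary carbon and should not enolise in the short handling time.

Step 6
Reactants: 8 (2R)-2-[(1R)-1,3,3-trimethyl-2-methylidenecyclohexyl]but-3-enal
Product: 9 (1R)-1,3,3-trimethyl-2-methylidene-1-[(3S)-pent-1-en-4-yn-3-yl]cyclohexane
Conditions: TMSCHN2, n-BuLi, THF, −78 °C → 0 °C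
Reagents that add atoms: trimethylsilyldiazomethane, C[Si](C)(C)C=[N+]=[N-]
Why: Colvin-type one-carbon homologation, in which the lithiated diazo reagent adds to the aldehyde at −78 °C and Peterson elimination, loss of N2 and 1,2-H shift of the alkylidene carbene give the terminal alkyne without a base-mediated equilibration at C9.

Step 7
Reactants: 9 (1R)-1,3,3-trimethyl-2-methylidene-1-[(3S)-pent-1-en-4-yn-3-yl]cyclohexane
Product: 11 (1R)-1-[(1E,3R)-1-iodo-2-methylpenta-1,4-dien-3-yl]-1,3,3-trimethyl-2-methylidenecyclohexane, via alkenyldimethylalane 10 (not isolated)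
Conditions: Me3Al (3 equiv), Cp2ZrCl2 (0.5 equiv), ClCH2CH2Cl, rt; then I2, THF, −30 → 0 °C
Reagents that add atoms: trimethylaluminium, C[Al](C)C; iodine, II
Why: Zirconium-catalysed carboalumination (Negishi) adds Me–Al syn across the terminal alkyne with methyl on the inner carbon C8, and iodinolysis with retention gives the alkenyl iodide, the alkenes being far less reactive than the alkyne.

Step 8
Reactants: 11 (1R)-1-[(1E,3R)-1-iodo-2-methylpenta-1,4-dien-3-yl]-1,3,3-trimethyl-2-methylidenecyclohexane
Product: 12 (1S,4aS,8aS)-1-ethenyl-2,5,5,8a-tetramethyl-1,4,4a,5,6,7,8,8a-octahydronaphthalene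
Conditions: Bu3SnH (1.3 equiv) and AIBN (0.2 equiv) added over 8 h by syringe pump to 11 in PhH (5 mM), 80 °C
Reagents that add atoms: none
Why: The stannyl radical abstracts iodine to give the σ-vinyl radical at C7, which inverts rapidly (so the E geometry of 11 does not matter) and adds to the CH2 terminus C6 of the exocyclic alkene, and the tertiary C5 radical so formed takes hydrogen from the stannane. The closest known reaction type is the tin-hydride vinyl (and aryl) radical cyclization onto 1,1-disubstituted alkenes, including the 5-exo/3-exo/ring-opening (homoallyl–cyclopropylcarbinyl) rearrangement, which would carry any 5-exo radical to the same six-membered C5 radical. Ring B is closed in the 6-endo-trig mode and keeps the C7=C8 double bond, with its methyl group, inside the ring. The new stereocentre C5 is set by axial hydrogen transfer to the face opposite the axial methyl groups on C10 and C4, which gives the trans ring fusion. The step needs endo over exo regioselectivity and cyclization ahead of reduction: the first is secured by C5 being fully substituted and flanked by the quaternary carbons C4 and C10, the second by the low stationary stannane concentration. The C9 vinyl group can only be reached through 4-exo or 5-endo closure and should stay untouched.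

Step 9
Reactants: 13 geranyl bromide; 14 1-(trimethylsilyl)propyne
Product: 16 [(5E)-6,10-dimethylundeca-5,9-dien-1-yn-1-yl](trimethyl)silane, via 3-lithio-1-(trimethylsilyl)propyne 15 (not isolated)
Conditions: n-BuLi, THF, −78 °C; then 13, −78 °C → rt
Reagents that add atoms: none
Why: Propargylic lithiation of the silylpropyne and SN2 alkylation by the primary allylic bromide, the silyl group steering attack to the propargylic carbon and the E alkene of the geranyl unit being retained.

Step 10
Reactants: 16 [(5E)-6,10-dimethylundeca-5,9-dien-1-yn-1-yl](trimethyl)silane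
Product: 17 (5E)-6,10-dimethylundeca-5,9-dien-1-yne
Conditions: K2CO3, MeOH, rt
Reagents that add atoms: none
Why: Base-catalysed methanolysis of the alkynyl–silicon bond frees the terminal alkyne.

Step 11
Reactants: 17 (5E)-6,10-dimethylundeca-5,9-dien-1-yne
Product: 19 (1E,5E)-1-iodo-2,6,10-trimethylundeca-1,5,9-triene, via alkenyldimethylalane 18 (not isolated)
Conditions: Me3Al (2 equiv), Cp2ZrCl2 (0.25 equiv), CH2Cl2, 0 °C → rt; then I2, THF, −30 → 0 °C
Reagents that add atoms: trimethylaluminium, C[Al](C)C; iodine, II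
Why: Zirconium-catalysed syn carboalumination of the terminal alkyne followed by iodinolysis with retention fixes the E trisubstituted alkene, the trisubstituted alkenes of the chain being inert.

Step 12
Reactants: 12 (1S,4aS,8aS)-1-ethenyl-2,5,5,8a-tetramethyl-1,4,4a,5,6,7,8,8a-octahydronaphthalene; 19 (1E,5E)-1-iodo-2,6,10-trimethylundeca-1,5,9-triene
Product: 21 CNP0141177.1 (target), via B-alkyl-9-BBN adduct 20 (not isolated)
Conditions: 12, 9-BBN (1.2 equiv), THF, 0 °C → rt; then H2O, 19, Pd(dppf)Cl2 (5 mol%), AsPh3, Cs2CO3, DMF/THF, rt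
Reagents that add atoms: none
Why: B-alkyl Suzuki–Miyaura coupling, in which 9-BBN adds anti-Markovnikov only to the monosubstituted vinyl group (the trisubstituted ring alkene is inert and the chain alkenes arrive after the borane is consumed) and the sp3–sp2 coupling keeps the E geometry of the iodide; no stereocentre is formed or touched.

## Compound list

1 | β-cyclocitral (2,6,6-trimethylcyclohex-1-ene-1-carbaldehyde) | CC1=C(C=O)C(C)(C)CCC1 | starting material
2 | β-cyclogeraniol, (2,6,6-trimethylcyclohex-1-en-1-yl)methanol | CC1=C(CO)C(C)(C)CCC1 | intermediate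
3 | but-3-enoic acid | C=CCC(=O)O | starting material
4 | (2,6,6-trimethylcyclohex-1-en-1-yl)methyl but-3-enoate | C=CCC(=O)OCC1=C(C)CCCC1(C)C | intermediate
5 | boron ketene acetal of 4: O-[(4R,5R)-1,3-bis{[3,5-bis(trifluoromethyl)phenyl]sulfonyl}-4,5-diphenyl-1,3,2-diazaborolidin-2-yl] dienolate, vinyl cis to O–B | C=C/C=C(\OB1N(S(=O)(=O)c2cc(cc(c2)C(F)(F)F)C(F)(F)F)[C@H](c2ccccc2)[C@@H](c2ccccc2)N1S(=O)(=O)c1cc(cc(c1)C(F)(F)F)C(F)(F)F)OCC1=C(C)CCCC1(C)C | intermediate
6 | (2R)-2-[(1R)-1,3,3-trimethyl-2-methylidenecyclohexyl]but-3-enoic acid | C=C[C@@H](C(=O)O)[C@@]1(C)CCCC(C)(C)C1=C | intermediate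
7 | (2R)-2-[(1R)-1,3,3-trimethyl-2-methylidenecyclohexyl]but-3-en-1-ol | C=C[C@@H](CO)[C@@]1(C)CCCC(C)(C)C1=C | intermediate
8 | (2R)-2-[(1R)-1,3,3-trimethyl-2-methylidenecyclohexyl]but-3-enal | C=C[C@@H](C=O)[C@@]1(C)CCCC(C)(C)C1=C | intermediate
9 | (1R)-1,3,3-trimethyl-2-methylidene-1-[(3S)-pent-1-en-4-yn-3-yl]cyclohexane | C=C[C@@H](C#C)[C@@]1(C)CCCC(C)(C)C1=C | intermediate
10 | (E)-alkenyldimethylalane from 9 (AlMe2 on C7, methyl on C8) | C=C[C@@H](/C(C)=C/[Al](C)C)[C@@]1(C)CCCC(C)(C)C1=C | intermediate
11 | (1R)-1-[(1E,3R)-1-iodo-2-methylpenta-1,4-dien-3-yl]-1,3,3-trimethyl-2-methylidenecyclohexane | C=C[C@@H](/C(C)=C/I)[C@@]1(C)CCCC(C)(C)C1=C | intermediate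
12 | (1S,4aS,8aS)-1-ethenyl-2,5,5,8a-tetramethyl-1,4,4a,5,6,7,8,8a-octahydronaphthalene (9-vinyl-drim-7-ene) | C=C[C@H]1C(C)=CC[C@H]2C(C)(C)CCC[C@]12C | intermediate
13 | geranyl bromide, (2E)-1-bromo-3,7-dimethylocta-2,6-diene | CC(C)=CCC/C(C)=C/CBr | starting material
14 | 1-(trimethylsilyl)propyne | CC#C[Si](C)(C)C | starting material
15 | 3-lithio-1-(trimethylsilyl)propyne | [Li]CC#C[Si](C)(C)C | intermediate
16 | [(5E)-6,10-dimethylundeca-5,9-dien-1-yn-1-yl](trimethyl)silane | CC(C)=CCC/C(C)=C/CCC#C[Si](C)(C)C | intermediate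
17 | (5E)-6,10-dimethylundeca-5,9-dien-1-yne | CC(C)=CCC/C(C)=C/CCC#C | intermediate
18 | (1E,5E)-alkenyldimethylalane from 17 | CC(C)=CCC/C(C)=C/CC/C(C)=C/[Al](C)C | intermediate
19 | (1E,5E)-1-iodo-2,6,10-trimethylundeca-1,5,9-triene | CC(C)=CCC/C(C)=C/CC/C(C)=C/I | intermediate
20 | 9-{2-[(1S,4aS,8aS)-2,5,5,8a-tetramethyl-1,4,4a,5,6,7,8,8a-octahydronaphthalen-1-yl]ethyl}-9-borabicyclo[3.3.1]nonane | C1CC2CCCC(C1)B2CC[C@H]1C(C)=CC[C@H]2C(C)(C)CCC[C@]12C | intermediate
21 | CNP0141177.1, (1S,4aS,8aS)-2,5,5,8a-tetramethyl-1-[(3E,7E)-4,8,12-trimethyltrideca-3,7,11-trien-1-yl]-1,4,4a,5,6,7,8,8a-octahydronaphthalene | CC(C)=CCC/C(C)=C/CC/C(C)=C/CC[C@H]1C(C)=CC[C@H]2C(C)(C)CCC[C@]12C | target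

## Step count and risks

Total step count: 12. Longest linear sequence: 9 (steps 1–8 and 12). No protecting groups are used.

Steps most likely to fail:

1. Step 3. The [3,3] shift at the fully substituted alkene terminus may be slow enough for the boron dienolate to decay. The Lewis-acidic boron reagent may ionise the allylic ester. Face control or enolate geometry may be incomplete, which would erode the enantiomeric or diastereomeric purity at C9/C10. Fallback, from 4: deprotonation with LDA in THF/DMPU at −78 °C in the presence of TMSCl should give the (Z)-silyl ketene acetal F1, which on warming to 60 °C should rearrange to the racemic trimethylsilyl ester F2. Hydrolytic work-up gives the racemic acid F3 with the relative configuration of 6. Classical resolution follows, by crystallisation of the (R)-1-phenylethylammonium salt F4 (or of the mirror-image salt with the (S)-amine from the mother liquor, whichever crystallises with the wanted acid), and acidification returns to 6.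

2. Step 8. The vinyl radical may be quenched before it closes the ring, by hydrogen transfer from the stannane or by a 1,5-hydrogen shift from the C10 methyl or C1 methylene. Hydrogen delivery to the C5 radical may also be less face-selective than expected. Fallback, from 6, with a longer-lived, electrophilic α-keto radical and no alkenyl iodide: MeLi (2.2 equiv, Et2O, 0 °C) converts the acid into methyl ketone F5. LDA/TMSCl (THF, −78 °C) gives the kinetic silyl enol ether F6 and NBS (THF, −78 °C) the bromomethyl ketone F7. Bu3SnH/AIBN at high dilution in benzene closes ring B by 6-endo attack of the C7 α-keto radical on C6, with the same facial bias at C5, to give bicyclic ketone F8. KHMDS/PhNTf2 (THF, −78 °C) traps the less hindered C7 enolate as enol triflate F9, and MeMgBr with Fe(acac)3 (THF/NMP, −20 °C) installs the C8 methyl group and returns to 12.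

3. Step 6. The basic diazo reagent may enolise the α-vinyl aldehyde, leading to epimerisation at C9 or to migration of the vinyl double bond into conjugation. Fallback, from 8: the aldehyde meets only the neutral ylide from CBr4/PPh3 (CH2Cl2, 0 °C) and gives the dibromo-olefin F10. Bromine–lithium exchange and rearrangement with n-BuLi (2.1 equiv, THF, −78 °C), then water, returns to 9.

Further compounds

F1 | step 3 | (Z)-silyl ketene acetal of 4, vinyl cis to O–Si | C=C/C=C(\O[Si](C)(C)C)OCC1=C(C)CCCC1(C)C
F2 | step 3 | racemic trimethylsilyl (2R*)-2-[(1R*)-1,3,3-trimethyl-2-methylidenecyclohexyl]but-3-enoate | C=C[C@@H](C(=O)O[Si](C)(C)C)[C@@]1(C)CCCC(C)(C)C1=C.C=C[C@H](C(=O)O[Si](C)(C)C)[C@]1(C)CCCC(C)(C)C1=C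
F3 | step 3 | racemic (2R*)-2-[(1R*)-1,3,3-trimethyl-2-methylidenecyclohexyl]but-3-enoic acid | C=C[C@@H](C(=O)O)[C@@]1(C)CCCC(C)(C)C1=C.C=C[C@H](C(=O)O)[C@]1(C)CCCC(C)(C)C1=C
F4 | step 3 | (R)-1-phenylethylammonium (2R)-2-[(1R)-1,3,3-trimethyl-2-methylidenecyclohexyl]but-3-enoate | C=C[C@@H](C(=O)[O-])[C@@]1(C)CCCC(C)(C)C1=C.C[C@@H]([NH3+])c1ccccc1
F5 | step 8 | (3R)-3-[(1R)-1,3,3-trimethyl-2-methylidenecyclohexyl]pent-4-en-2-one | C=C[C@@H](C(C)=O)[C@@]1(C)CCCC(C)(C)C1=C
F6 | step 8 | trimethyl({(3R)-3-[(1R)-1,3,3-trimethyl-2-methylidenecyclohexyl]penta-1,4-dien-2-yl}oxy)silane | C=C[C@@H](C(=C)O[Si](C)(C)C)[C@@]1(C)CCCC(C)(C)C1=C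
F7 | step 8 | (3R)-1-bromo-3-[(1R)-1,3,3-trimethyl-2-methylidenecyclohexyl]pent-4-en-2-one | C=C[C@@H](C(=O)CBr)[C@@]1(C)CCCC(C)(C)C1=C
F8 | step 8 | (1R,4aS,8aS)-1-ethenyl-5,5,8a-trimethyloctahydronaphthalen-2(1H)-one | C=C[C@H]1C(=O)CC[C@H]2C(C)(C)CCC[C@]12C
F9 | step 8 | (1R,4aS,8aS)-1-ethenyl-5,5,8a-trimethyl-1,4,4a,5,6,7,8,8a-octahydronaphthalen-2-yl trifluoromethanesulfonate | C=C[C@H]1C(OS(=O)(=O)C(F)(F)F)=CC[C@H]2C(C)(C)CCC[C@]12C
F10 | step 6 | (1R)-1-[(3S)-1,1-dibromopenta-1,4-dien-3-yl]-1,3,3-trimethyl-2-methylidenecyclohexane | C=C[C@@H](C=C(Br)Br)[C@@]1(C)CCCC(C)(C)C1=C
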